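**Retrosynthetic overview**
1. Ring carbons: C-1 (methyl, vinyl), C-2 (CH2), C-3 (O-acyl), C-4 (acrylic acid), C-5 (OH), C-6 (hydroxypropenyl). The acid and the C-5 hydroxyl come from chlorite oxidation of a cis-fused lactol; the C-3 ester comes from the C-3 alcohol and silylated (R)-3,4-dihydroxy-2-methylenebutanoic acid.
2. Key disconnection, C-4–C(acrylate): 5-exo vinyl-radical cyclization of a C-5 O-(2-bromo-1-methoxyallyl) acetal onto the C-3/C-4 silyl enol ether. It sets C-4 and, by hydrogen-atom transfer, C-3.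
3. The radical precursor comes from a 2-alkenyl-3-methyl-3-vinyl-5-alkoxycyclohexanone (ketone reduction, acetal exchange, C-3 oxidation). That ketone comes from a 5-alkoxy-3-methylcyclohexenone by vinyl 1,4-addition trans to the alkoxy group and enolate α-alkenylation.
4. The enone comes from an amine-catalysed enantioselective aldol condensation of 4-alkoxyheptane-2,6-dione, itself from ethyl formate and two methallyl Grignard units.
5. Ring order: carbocycle first (aldol condensation), tetrahydrofuran acetal second (radical step); the latter is opened again in the last oxidation.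

Assumption: the quinidine-derived primary amine gives the 5R enone 6; if the sense is reversed, its quinine-derived pseudo-enantiomer is used.

**Route**

Step 1
Reactants: 1 ethyl formate; 2 2-methylallylmagnesium chloride
Product: 3 2,6-dimethylhepta-1,6-dien-4-ol
Conditions: 2 (2.2 equiv), THF, 0 °C to rt; aq NH4Cl
Reagents that add atoms: none
Why: Double Grignard addition to a formate ester gives the symmetric secondary carbinol, so no stereocentre is formed.

Step 2
Reactants: 3 2,6-dimethylhepta-1,6-dien-4-ol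
Product: 4 1-{[(2,6-dimethylhepta-1,6-dien-4-yl)oxy]methyl}-4-methoxybenzene
Conditions: NaH, 4-MeOC6H4CH2Cl, Bu4NI (cat.), DMF, 0 °C to rt
Reagents that add atoms: 4-methoxybenzyl chloride, COc1ccc(CCl)cc1
Why: Williamson etherification installs an oxidatively removable ether on the future C-3 oxygen.

Step 3
Reactants: 4 1-{[(2,6-dimethylhepta-1,6-dien-4-yl)oxy]methyl}-4-methoxybenzene
Product: 5 4-[(4-methoxyphenyl)methoxy]heptane-2,6-dione
Conditions: O3, CH2Cl2–MeOH, −78 °C (indicator-dye end point); Me2S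
Reagents that add atoms: ozone, [O-][O+]=O
Why: Ozonolysis with reductive work-up cleaves both 1,1-disubstituted alkenes to methyl ketones, and the product is still achiral.

Step 4
Reactants: 5 4-[(4-methoxyphenyl)methoxy]heptane-2,6-dione
Product: 6 (5R)-5-[(4-methoxyphenyl)methoxy]-3-methylcyclohex-2-en-1-one
Conditions: 9-amino-9-deoxy-epi-quinidine (20 mol %), AcOH (60 mol %), PhMe, −15 °C
Reagents that add atoms: none
Why: Enamine-mediated intramolecular aldol condensation (Hajos–Parrish–Eder–Sauer–Wiechert type, primary-amine variant) in which the chiral amine differentiates the two enantiotopic acetonyl arms and so sets C-3 as R.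

Step 5
Reactants: 7 2-bromoprop-2-en-1-ol
Product: 8 [(2-bromoprop-2-en-1-yl)oxy](tert-butyl)dimethylsilane
Conditions: t-BuMe2SiCl, imidazole, CH2Cl2, rt
Reagents that add atoms: tert-butyldimethylsilyl chloride, CC(C)(C)[Si](C)(C)Cl
Why: Routine silylation of a primary alcohol.

Step 6
Reactants: 6 (5R)-5-[(4-methoxyphenyl)methoxy]-3-methylcyclohex-2-en-1-one; 9 vinylmagnesium bromide; 8 [(2-bromoprop-2-en-1-yl)oxy](tert-butyl)dimethylsilane
Product: 12 (2S,3S,5R)-2-(3-{[tert-butyl(dimethyl)silyl]oxy}prop-1-en-2-yl)-3-ethenyl-5-[(4-methoxyphenyl)methoxy]-3-methylcyclohexan-1-one, via bromomagnesium enolate 10 (not isolated), via chlorozinc enolate 11 (not isolated)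
Conditions: 9 (1.1 equiv), CuBr·SMe2 (10 mol %), THF, −40 °C; ZnCl2; Pd2(dba)3 (2.5 mol %), P(t-Bu)3·HBF4 (10 mol %), 8, 45 °C; then DBU (cat.), CH2Cl2, 0 °C
Reagents that add atoms: none
Why: Proposed new method: a one-pot merger of a Kharasch-type copper-catalysed 1,4-addition with a palladium-catalysed α-alkenylation of the regiodefined zinc enolate; vinyl enters axially, trans to the equatorial alkoxy group, setting quaternary C-1, the enolate then transmetalates to the alkenylpalladium bromide and reductive elimination forms the C-6–C bond (closest known reactions: enolate trapping after cuprate addition and Buchwald–Hartwig-type ketone α-vinylation), and DBU converges C-6 on the equatorial epimer because the equatorial methyl and alkoxy groups lock the chair.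

Step 7
Reactants: 12 (2S,3S,5R)-2-(3-{[tert-butyl(dimethyl)silyl]oxy}prop-1-en-2-yl)-3-ethenyl-5-[(4-methoxyphenyl)methoxy]-3-methylcyclohexan-1-one
Product: 13 (1R,2S,3S,5R)-2-(3-{[tert-butyl(dimethyl)silyl]oxy}prop-1-en-2-yl)-3-ethenyl-5-[(4-methoxyphenyl)methoxy]-3-methylcyclohexan-1-ol
Conditions: SmI2, H2O, Et3N, THF, rt
Reagents that add atoms: none
Why: Single-electron (ketyl) reduction gives the more stable equatorial C-5 alcohol, trans to the C-6 side chain, because an axial hydroxyl would be syn-diaxial to the axial vinyl group.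

Step 8
Reactants: 13 (1R,2S,3S,5R)-2-(3-{[tert-butyl(dimethyl)silyl]oxy}prop-1-en-2-yl)-3-ethenyl-5-[(4-methoxyphenyl)methoxy]-3-methylcyclohexan-1-ol; 14 2-bromo-3,3-dimethoxyprop-1-ene
Product: 15 1-({[(1R,3S,4S,5R)-5-[(2-bromo-1-methoxyprop-2-en-1-yl)oxy]-4-(3-{[tert-butyl(dimethyl)silyl]oxy}prop-1-en-2-yl)-3-ethenyl-3-methylcyclohexyl]oxy}methyl)-4-methoxybenzene (both acetal epimers)
Conditions: 14 (3 equiv), PPTS (cat.), PhMe, 50 °C, 5 Å sieves
Reagents that add atoms: none
Why: Acid-catalysed transacetalisation exchanges one methoxy group for the C-5 alcohol; the new acetal centre forms as a mixture that is removed later.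

Step 9
Reactants: 15 mixed acetal 4-methoxybenzyl ether (name as in step 8)
Product: 16 (1R,3S,4S,5R)-5-[(2-bromo-1-methoxyprop-2-en-1-yl)oxy]-4-(3-{[tert-butyl(dimethyl)silyl]oxy}prop-1-en-2-yl)-3-ethenyl-3-methylcyclohexan-1-ol
Conditions: DDQ, CH2Cl2–pH 7 buffer, 0 °C
Reagents that add atoms: none
Why: Oxidative cleavage of the 4-methoxybenzyl ether by benzylic hydride abstraction and hydrolysis leaves alkenes, acetal and silyl ether untouched.

Step 10
Reactants: 16 (1R,3S,4S,5R)-5-[(2-bromo-1-methoxyprop-2-en-1-yl)oxy]-4-(3-{[tert-butyl(dimethyl)silyl]oxy}prop-1-en-2-yl)-3-ethenyl-3-methylcyclohexan-1-ol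
Product: 17 (3S,4S,5R)-5-[(2-bromo-1-methoxyprop-2-en-1-yl)oxy]-4-(3-{[tert-butyl(dimethyl)silyl]oxy}prop-1-en-2-yl)-3-ethenyl-3-methylcyclohexan-1-one
Conditions: Dess–Martin periodinane, NaHCO3, CH2Cl2, rt
Reagents that add atoms: none
Why: Dess–Martin oxidation erases the C-3 stereocentre, which has served as the control element for C-1, C-6 and C-5 and is re-created in step 12.

Step 11
Reactants: 17 (3S,4S,5R)-5-[(2-bromo-1-methoxyprop-2-en-1-yl)oxy]-4-(3-{[tert-butyl(dimethyl)silyl]oxy}prop-1-en-2-yl)-3-ethenyl-3-methylcyclohexan-1-one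
Product: 18 {[(3S,4S,5S)-3-[(2-bromo-1-methoxyprop-2-en-1-yl)oxy]-4-(3-{[tert-butyl(dimethyl)silyl]oxy}prop-1-en-2-yl)-5-ethenyl-5-methylcyclohex-1-en-1-yl]oxy}(trimethyl)silane
Conditions: LiN(SiMe3)2, Me3SiCl (internal quench), THF, −78 °C
Reagents that add atoms: chlorotrimethylsilane, C[Si](C)(C)Cl
Why: Kinetic deprotonation goes to C-4 because the C-2 methylene is neopentylic, and the equatorial C-5–O bond lies in the enolate plane so β-elimination is stereoelectronically slow.

Step 12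
Reactants: 18 silyl enol ether (name as in step 11)
Product: 20 (3aR,4R,6S,7S,7aS)-7-(3-{[tert-butyl(dimethyl)silyl]oxy}prop-1-en-2-yl)-6-ethenyl-2-methoxy-6-methyl-3-methylideneoctahydro-1-benzofuran-4-ol (acetal epimers), via trimethylsilyl ether 19 (not isolated)
Conditions: Bu3SnH (1.3 equiv, slow addition), AIBN (cat.), PhH (0.01 M), 80 °C; then K2CO3, MeOH, 0 °C
Reagents that add atoms: none
Why: Proposed new method: a Ueno–Stork-type haloacetal radical cyclization run with a vinyl radical and a silyl enol ether acceptor; Bu3Sn• abstracts bromine, the σ-vinyl radical adds 5-exo-trig to C-4 through the only accessible cis-fused transition state (C-4 cis to the C-5 oxygen), and the α-silyloxy radical at C-3 takes hydrogen from Bu3SnH anti to the new axial C-4 bond (C-3 oxygen equatorial, cis to C-4); the closest known reactions are the Ueno–Stork bromoacetal cyclization and Stork vinyl-radical cyclizations.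

Step 13
Reactants: 21 (2R)-but-3-ene-1,2-diol
Product: 22 (3R)-3,4-bis{[tert-butyl(dimethyl)silyl]oxy}but-1-ene
Conditions: t-BuMe2SiCl (2.2 equiv), imidazole, DMF, rt
Reagents that add atoms: tert-butyldimethylsilyl chloride, CC(C)(C)[Si](C)(C)Cl
Why: Bis-silylation of the diol does not touch the stereocentre.

Step 14
Reactants: 22 (3R)-3,4-bis{[tert-butyl(dimethyl)silyl]oxy}but-1-ene
Product: 24 (3S)-2-bromo-3,4-bis{[tert-butyl(dimethyl)silyl]oxy}but-1-ene, via vicinal dibromide 23 (not isolated)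
Conditions: Br2, CH2Cl2, −78 °C; DBU, 40 °C
Reagents that add atoms: bromine, BrBr
Why: Anti addition of bromine then E2 loss of HBr through the more acidic C-2 hydrogen gives the 2-bromoalkene; the carbinol centre is not involved (the descriptor changes only by priority).

Step 15
Reactants: 24 (3S)-2-bromo-3,4-bis{[tert-butyl(dimethyl)silyl]oxy}but-1-ene
Product: 25 (3R)-3,4-bis{[tert-butyl(dimethyl)silyl]oxy}-2-methylidenebutanoic acid
Conditions: t-BuLi (2.1 equiv), Et2O, −78 °C; CO2; aq HCl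
Reagents that add atoms: carbon dioxide, O=C=O
Why: Bromine–lithium exchange and carboxylation of the alkenyllithium retain the adjacent stereocentre.

Step 16
Reactants: 20 bicyclic acetal alcohol (name as in step 12); 25 (3R)-3,4-bis{[tert-butyl(dimethyl)silyl]oxy}-2-methylidenebutanoic acid
Product: 26 (3aR,4R,6S,7S,7aS)-7-(3-{[tert-butyl(dimethyl)silyl]oxy}prop-1-en-2-yl)-6-ethenyl-2-methoxy-6-methyl-3-methylideneoctahydro-1-benzofuran-4-yl (3R)-3,4-bis{[tert-butyl(dimethyl)silyl]oxy}-2-methylidenebutanoate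
Conditions: 2,4,6-Cl3C6H2COCl, Et3N, THF; 20, DMAP, PhMe, 40 °C
Reagents that add atoms: none
Why: Yamaguchi esterification through the mixed anhydride acylates the equatorial C-3 alcohol under basic conditions that spare the acetal.

Step 17
Reactants: 26 silylated ester acetal (name as in step 16)
Product: 27 (3aR,4R,6S,7S,7aS)-6-ethenyl-2-hydroxy-7-(3-hydroxyprop-1-en-2-yl)-6-methyl-3-methylideneoctahydro-1-benzofuran-4-yl (3R)-3,4-dihydroxy-2-methylidenebutanoate (lactol epimers)
Conditions: 48% aq HF, MeCN, 0 °C to rt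
Reagents that add atoms: water, O
Why: Aqueous HF removes the three silyl ethers and hydrolyses the methyl acetal to the lactol in one operation without touching the ring stereocentres.

Step 18
Reactants: 27 lactol tetraol (name as in step 17)
Product: 28 2-[(1S,2S,3S,4S,6R)-6-{[(3R)-3,4-dihydroxy-2-methylidenebutanoyl]oxy}-4-ethenyl-2-hydroxy-3-(3-hydroxyprop-1-en-2-yl)-4-methylcyclohexyl]prop-2-enoic acid (target)
Conditions: NaClO2, NaH2PO4, 2-methylbut-2-ene, t-BuOH–H2O, 0 °C; work-up at pH 4–5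
Reagents that add atoms: sodium chlorite, [Na+].[O-]Cl=O
Why: Pinnick (Lindgren–Kraus) oxidation of the open-chain 2-substituted acrolein tautomer of the lactol gives the acrylic acid and frees the C-5 hydroxyl, alcohols and alkenes being inert to chlorite when the hypochlorite is scavenged.

**Compound list**
1 | ethyl formate | CCOC=O | starting material
2 | 2-methylallylmagnesium chloride | CC(=C)C[Mg]Cl | starting material
3 | 2,6-dimethylhepta-1,6-dien-4-ol | CC(=C)CC(O)CC(C)=C | intermediate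
4 | 1-{[(2,6-dimethylhepta-1,6-dien-4-yl)oxy]methyl}-4-methoxybenzene | CC(=C)CC(OCc1ccc(OC)cc1)CC(C)=C | intermediate
5 | 4-[(4-methoxyphenyl)methoxy]heptane-2,6-dione | CC(=O)CC(OCc1ccc(OC)cc1)CC(C)=O | intermediate
6 | (5R)-5-[(4-methoxyphenyl)methoxy]-3-methylcyclohex-2-en-1-one | CC=1C[C@@H](OCc2ccc(OC)cc2)CC(=O)C=1 | intermediate
7 | 2-bromoprop-2-en-1-ol | OCC(Br)=C | starting material
8 | [(2-bromoprop-2-en-1-yl)oxy](tert-butyl)dimethylsilane | C=C(Br)CO[Si](C)(C)C(C)(C)C | intermediate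
9 | vinylmagnesium bromide | C=C[Mg]Br | starting material
10 | bromomagnesium (3S,5R)-3-ethenyl-5-[(4-methoxyphenyl)methoxy]-3-methylcyclohex-1-en-1-olate | C=C[C@]1(C)C[C@@H](OCc2ccc(OC)cc2)CC(O[Mg]Br)=C1 | intermediate
11 | chlorozinc (3S,5R)-3-ethenyl-5-[(4-methoxyphenyl)methoxy]-3-methylcyclohex-1-en-1-olate | C=C[C@]1(C)C[C@@H](OCc2ccc(OC)cc2)CC(O[Zn]Cl)=C1 | intermediate
12 | (2S,3S,5R)-2-(3-{[tert-butyl(dimethyl)silyl]oxy}prop-1-en-2-yl)-3-ethenyl-5-[(4-methoxyphenyl)methoxy]-3-methylcyclohexan-1-one | C=C[C@]1(C)C[C@@H](OCc2ccc(OC)cc2)CC(=O)[C@@H]1C(=C)CO[Si](C)(C)C(C)(C)C | intermediate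
13 | (1R,2S,3S,5R)-2-(3-{[tert-butyl(dimethyl)silyl]oxy}prop-1-en-2-yl)-3-ethenyl-5-[(4-methoxyphenyl)methoxy]-3-methylcyclohexan-1-ol | C=C[C@]1(C)C[C@@H](OCc2ccc(OC)cc2)C[C@@H](O)[C@@H]1C(=C)CO[Si](C)(C)C(C)(C)C | intermediate
14 | 2-bromo-3,3-dimethoxyprop-1-ene | C=C(Br)C(OC)OC | starting material
15 | 1-({[(1R,3S,4S,5R)-5-[(2-bromo-1-methoxyprop-2-en-1-yl)oxy]-4-(3-{[tert-butyl(dimethyl)silyl]oxy}prop-1-en-2-yl)-3-ethenyl-3-methylcyclohexyl]oxy}methyl)-4-methoxybenzene (acetal carbon undefined, both epimers) | C=C[C@]1(C)C[C@@H](OCc2ccc(OC)cc2)C[C@@H](OC(OC)C(Br)=C)[C@@H]1C(=C)CO[Si](C)(C)C(C)(C)C | intermediate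
16 | (1R,3S,4S,5R)-5-[(2-bromo-1-methoxyprop-2-en-1-yl)oxy]-4-(3-{[tert-butyl(dimethyl)silyl]oxy}prop-1-en-2-yl)-3-ethenyl-3-methylcyclohexan-1-ol (acetal epimers) | C=C[C@]1(C)C[C@@H](O)C[C@@H](OC(OC)C(Br)=C)[C@@H]1C(=C)CO[Si](C)(C)C(C)(C)C | intermediate
17 | (3S,4S,5R)-5-[(2-bromo-1-methoxyprop-2-en-1-yl)oxy]-4-(3-{[tert-butyl(dimethyl)silyl]oxy}prop-1-en-2-yl)-3-ethenyl-3-methylcyclohexan-1-one (acetal epimers) | C=C[C@]1(C)CC(=O)C[C@@H](OC(OC)C(Br)=C)[C@@H]1C(=C)CO[Si](C)(C)C(C)(C)C | intermediate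
18 | {[(3S,4S,5S)-3-[(2-bromo-1-methoxyprop-2-en-1-yl)oxy]-4-(3-{[tert-butyl(dimethyl)silyl]oxy}prop-1-en-2-yl)-5-ethenyl-5-methylcyclohex-1-en-1-yl]oxy}(trimethyl)silane (acetal epimers) | C=C[C@]1(C)CC(O[Si](C)(C)C)=C[C@@H](OC(OC)C(Br)=C)[C@@H]1C(=C)CO[Si](C)(C)C(C)(C)C | intermediate
19 | tert-butyl(dimethyl){[2-((3aS,4R,6S,7S,7aS)-6-ethenyl-2-methoxy-6-methyl-3-methylidene-4-[(trimethylsilyl)oxy]octahydro-1-benzofuran-7-yl)prop-2-en-1-yl]oxy}silane (acetal epimers) | C=C[C@]1(C)C[C@@H](O[Si](C)(C)C)[C@H]2C(=C)C(OC)O[C@H]2[C@@H]1C(=C)CO[Si](C)(C)C(C)(C)C | intermediate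
20 | (3aR,4R,6S,7S,7aS)-7-(3-{[tert-butyl(dimethyl)silyl]oxy}prop-1-en-2-yl)-6-ethenyl-2-methoxy-6-methyl-3-methylideneoctahydro-1-benzofuran-4-ol (acetal epimers) | C=C[C@]1(C)C[C@@H](O)[C@H]2C(=C)C(OC)O[C@H]2[C@@H]1C(=C)CO[Si](C)(C)C(C)(C)C | intermediate
21 | (2R)-but-3-ene-1,2-diol | C=C[C@@H](O)CO | starting material
22 | (3R)-3,4-bis{[tert-butyl(dimethyl)silyl]oxy}but-1-ene | C=C[C@@H](O[Si](C)(C)C(C)(C)C)CO[Si](C)(C)C(C)(C)C | intermediate
23 | (3S)-1,2-dibromo-3,4-bis{[tert-butyl(dimethyl)silyl]oxy}butane (C-2 epimers) | BrCC(Br)[C@@H](O[Si](C)(C)C(C)(C)C)CO[Si](C)(C)C(C)(C)C | intermediate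
24 | (3S)-2-bromo-3,4-bis{[tert-butyl(dimethyl)silyl]oxy}but-1-ene | C=C(Br)[C@@H](O[Si](C)(C)C(C)(C)C)CO[Si](C)(C)C(C)(C)C | intermediate
25 | (3R)-3,4-bis{[tert-butyl(dimethyl)silyl]oxy}-2-methylidenebutanoic acid | OC(=O)C(=C)[C@@H](O[Si](C)(C)C(C)(C)C)CO[Si](C)(C)C(C)(C)C | intermediate
26 | (3aR,4R,6S,7S,7aS)-7-(3-{[tert-butyl(dimethyl)silyl]oxy}prop-1-en-2-yl)-6-ethenyl-2-methoxy-6-methyl-3-methylideneoctahydro-1-benzofuran-4-yl (3R)-3,4-bis{[tert-butyl(dimethyl)silyl]oxy}-2-methylidenebutanoate (acetal epimers) | C=C[C@]1(C)C[C@@H](OC(=O)C(=C)[C@@H](O[Si](C)(C)C(C)(C)C)CO[Si](C)(C)C(C)(C)C)[C@H]2C(=C)C(OC)O[C@H]2[C@@H]1C(=C)CO[Si](C)(C)C(C)(C)C | intermediate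
27 | (3aR,4R,6S,7S,7aS)-6-ethenyl-2-hydroxy-7-(3-hydroxyprop-1-en-2-yl)-6-methyl-3-methylideneoctahydro-1-benzofuran-4-yl (3R)-3,4-dihydroxy-2-methylidenebutanoate (lactol epimers) | C=C[C@]1(C)C[C@@H](OC(=O)C(=C)[C@@H](O)CO)[C@H]2C(=C)C(O)O[C@H]2[C@@H]1C(=C)CO | intermediate
28 | 2-[(1S,2S,3S,4S,6R)-6-{[(3R)-3,4-dihydroxy-2-methylidenebutanoyl]oxy}-4-ethenyl-2-hydroxy-3-(3-hydroxyprop-1-en-2-yl)-4-methylcyclohexyl]prop-2-enoic acid | C=C[C@]1(C)C[C@@H](OC(=O)C(=C)[C@@H](O)CO)[C@@H](C(=C)C(=O)O)[C@@H](O)[C@@H]1C(=C)CO | target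

**Step count**
Total step count: 18. Longest linear sequence: 14 steps (steps 1–4, 6–12, 16–18).

**Three steps most likely to fail, each with a fallback**

Step 6 (one-pot 1,4-addition and α-alkenylation next to the new quaternary carbon). The zinc enolate may transmetalate slowly, and the C-6 epimer ratio under equilibration is estimated at only about 5:1. The fallback sets out from 6 and forms the C-6–C bond on an sp2 carbon before the quaternary centre exists. α-Iodination (I2, pyridine, CH2Cl2) gives (5R)-2-iodo-5-[(4-methoxyphenyl)methoxy]-3-methylcyclohex-2-en-1-one F1. The bromide 8 is converted (t-BuLi, −78 °C; Bu3SnCl) into tributyl(3-{[tert-butyl(dimethyl)silyl]oxy}prop-1-en-2-yl)stannane F2. Stille coupling of the two (Pd(PPh3)4, CuI, DMF, 50 °C) gives the cross-conjugated dienone (5R)-2-(3-{[tert-butyl(dimethyl)silyl]oxy}prop-1-en-2-yl)-5-[(4-methoxyphenyl)methoxy]-3-methylcyclohex-2-en-1-one F3. Me3SiCl-accelerated addition of the vinyl cuprate made from 9 and CuI (THF, −78 °C), again trans to the alkoxy group, followed by axial protonation of the enolate at low temperature, comes back to the route at 12 with C-6 set kinetically.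

Step 7 (configuration at C-5). If the SmI2 reduction gives a mixture, the fallback sets out from 12 and replaces kinetic control by equilibration. NaBH4 in MeOH gives 13 together with its C-5 epimer (1S,2S,3S,5R)-2-(3-{[tert-butyl(dimethyl)silyl]oxy}prop-1-en-2-yl)-3-ethenyl-5-[(4-methoxyphenyl)methoxy]-3-methylcyclohexan-1-ol F4. Meerwein–Ponndorf–Verley/Oppenauer equilibration of the mixture (Al(Oi-Pr)3, i-PrOH, cat. acetone, PhMe, 80 °C) drains the axial alcohol into the equatorial one through reversible hydride transfer and comes back at 13.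

Step 12 (radical cyclization). Failure modes are 1,5-hydrogen transfer to the vinyl radical from the allylic C-6–H, premature reduction, and poor face selectivity of hydrogen transfer at C-3 (the axial vinyl group hinders the favoured face). The fallback sets out from 17 and closes the same ring by polar chemistry. Palladium-catalysed intramolecular α-alkenylation of the ketone (Pd(PPh3)4, KOt-Bu, THF, 60 °C) can form only the cis-fused five-membered ring through the C-4 enolate and gives (3aS,6S,7S,7aS)-7-(3-{[tert-butyl(dimethyl)silyl]oxy}prop-1-en-2-yl)-6-ethenyl-2-methoxy-6-methyl-3-methylidenehexahydro-1-benzofuran-4(2H)-one F5. Reduction of its ketone under thermodynamic control (SmI2, H2O, Et3N, THF; the axial C-3 alcohol would be syn-diaxial to the vinyl group) comes back at 20.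

Further compounds
F1 | step 6 | (5R)-2-iodo-5-[(4-methoxyphenyl)methoxy]-3-methylcyclohex-2-en-1-one | CC=1C[C@@H](OCc2ccc(OC)cc2)CC(=O)C=1I
F2 | step 6 | tributyl(3-{[tert-butyl(dimethyl)silyl]oxy}prop-1-en-2-yl)stannane | CCCC[Sn](CCCC)(CCCC)C(=C)CO[Si](C)(C)C(C)(C)C
F3 | step 6 | (5R)-2-(3-{[tert-butyl(dimethyl)silyl]oxy}prop-1-en-2-yl)-5-[(4-methoxyphenyl)methoxy]-3-methylcyclohex-2-en-1-one | CC=1C[C@@H](OCc2ccc(OC)cc2)CC(=O)C=1C(=C)CO[Si](C)(C)C(C)(C)C
F4 | step 7 | (1S,2S,3S,5R)-2-(3-{[tert-butyl(dimethyl)silyl]oxy}prop-1-en-2-yl)-3-ethenyl-5-[(4-methoxyphenyl)methoxy]-3-methylcyclohexan-1-ol | C=C[C@]1(C)C[C@@H](OCc2ccc(OC)cc2)C[C@H](O)[C@@H]1C(=C)CO[Si](C)(C)C(C)(C)C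
F5 | step 12 | (3aS,6S,7S,7aS)-7-(3-{[tert-butyl(dimethyl)silyl]oxy}prop-1-en-2-yl)-6-ethenyl-2-methoxy-6-methyl-3-methylidenehexahydro-1-benzofuran-4(2H)-one (acetal epimers) | C=C[C@]1(C)CC(=O)[C@H]2C(=C)C(OC)O[C@H]2[C@@H]1C(=C)CO[Si](C)(C)C(C)(C)C
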